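Start from what must be left over. One turn of the proposed cycle takes one starting material and one coupling partner. Call the ceiling the smaller of one and the partner charge over the starting-material charge: it is 100% in this flask. The charges here are equal, so unused partner should match unused starting material, apart from the micromolar amount on the catalyst.

| flask | starting material | coupling partner | scavenger | free catalyst | remark | time |
|---|---|---|---|---|---|---|
| north-east | 0.017 M | 0.012 M | 0.018 M | 12 µM | run made earlier |  |
| north | 0.026 M | 0.012 M | 0.018 M | 12 µM | run made earlier |  |
| south-west | 0.012 M | 0.012 M | 0.018 M | 24 µM | run made earlier |  |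
| flask | 0.012 M | 0.0120 M | 0.0180 M | 12 µM |  | 12 min |

| run | time / min | starting material / % | target / % |
|---|---|---|---|
| north-east | 2.00 | 81.0 | 19.9 |
| north-east | 4.00 | 63.0 | 36.2 |
| north-east | 5.00 | 56.1 | 44.4 |
| north-east | 8.00 | 38.8 | 61.1 |
| north | 0.833 | 94.2 | 5.7 |
| north | 2.50 | 83.5 | 16.8 |
| north | 5.00 | 70.0 | 30.1 |
| north | 8.00 | 58.5 | 41.7 |
| south-west | 0.500 | 86.2 | 13.4 |
| south-west | 1.33 | 66.0 | 34.4 |
| south-west | 3.00 | 33.3 | 66.8 |
| south-west | 8.00 | 1.4 | 98.6 |

(readings scatter by 0.3 percentage points)

- released group is meant together with its idle adduct
- the numbers in the tables scatter by 0.3 percentage points (one standard deviation)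
- what may be going on: starting material + free catalyst -> catalyst intermediate A; catalyst intermediate A -> catalyst intermediate B; coupling partner + catalyst intermediate B <-> catalyst intermediate C; catalyst intermediate C -> released group + catalyst intermediate D; catalyst intermediate D <-> free catalyst + target; coupling partner + released group <-> idle adduct; scavenger + released group -> scavenged by-product
- the earlier runs do not show how much of coupling partner is bound; that part of a forecast is a guess

* part of the starting material that has reacted at 12 min
* share of the unused coupling partner that is free and not bound as idle adduct, at 12 min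

Two chemists dispute how near the ceiling this flask comes. The first draws a straight line: the north run made target at 1.75 mM min⁻¹ up to 2.50 min, which reaches the ceiling after 6.87 min, earlier than 12 min.

The second objects that lines bend. The early pace of the south-west run promises 77.6% target at 3.00 min, but the reading is 66.8%. On this view the flask is that run with half the catalyst, so 12 min here counts as 6.00 min there, between its readings of 66.8% and 98.6%.

The forecast, from the second side, gives 93.8% reacted (91.5% to 96%) and 75% of unused partner free (40% to 95%), adding “binding looks modest, though this is largely a guess”.

The flask gives 94.0% reacted and 99.5% free.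

    starting material + free catalyst → catalyst intermediate A (k = 1450 L mol⁻¹ s⁻¹)
    catalyst intermediate A → catalyst intermediate B (k = 4.40 s⁻¹)
    coupling partner + catalyst intermediate B ⇌ catalyst intermediate C (K = 252 L mol⁻¹, k = 1280 L mol⁻¹ s⁻¹)
    catalyst intermediate C → released group + catalyst intermediate D (k = 18.2 s⁻¹)
    catalyst intermediate D ⇌ free catalyst + target (K = 0.0230 M, k = 1650 s⁻¹)
    coupling partner + released group ⇌ idle adduct, settled at all times (K = 579 L mol⁻¹)
    scavenger + released group → scavenged by-product (k = 72.9 L mol⁻¹ s⁻¹)

Against the ceiling of 100%, the flask keeps 6.0% of its starting material and 6.0% of its partner. The straight line holds early: 16.3% target at 1.20 min, where its pace gives 17.5%. At 12.0 min the flask holds 0.0113 M of scavenged by-product against 3.35 × 10⁻⁶ M of idle adduct. That adduct stands beside 7.21 × 10⁻⁴ M of free partner.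

In the neighbour flask charged with 0.0030 M of partner, the ceiling is 25.0%. That flask reaches 25.1%, with 0.0516% of its partner left and 99.9% of its catalyst standing as catalyst intermediate B.

The readings stem from a simulated flask from invented constants.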